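## Retrosynthetic overview

- The only ring (the cyclohexenone) is closed last, at C2=C3, by intramolecular aldol condensation of a (3R,4R)-3-silyloxy-4-geranylgeranylheptane-2,6-dione.
- The C6–C1(=O)–C2 arm comes from an aldehyde by homologation to the methyl ketone (1-ethoxyethylidene Wittig, then enol ether hydrolysis).
- The C4–C5 bond and both stereocentres come from one amine-catalysed anti cross-aldol of geranylgeranylacetaldehyde (donor) with methylglyoxal (acceptor); anti in the chain becomes cis on the ring.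
- The donor aldehyde comes from SN2 alkylation of an acetaldehyde aza-enolate with geranylgeranyl bromide, made from all-E geranylgeraniol.

Assumption: "geranylgeranyl" means (2E,6E,10E)-3,7,11,15-tetramethylhexadeca-2,6,10,14-tetraen-1-yl, and ring atoms are numbered as in the target (C1 carbonyl, C4 carbinol, C5 bearing the side chain).

Descriptor note: the side-chain carbon is S in aldehydes 10 and 11 and R from 12 onward only because substituent priorities change; no centre is inverted.

## Route

Step 1
Reactants: 1 (2E,6E,10E)-geranylgeraniol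
Product: 2 geranylgeranyl bromide
Conditions: PBr3 (0.4 equiv), Et2O, −10 °C, 30 min; used crude
Reagents that add atoms: phosphorus tribromide, BrP(Br)Br
Why: Alcohol-to-bromide substitution with PBr3 proceeds by SN2 displacement of the phosphite ester at the primary allylic carbon at low temperature, so no allylic transposition occurs and all three E-alkenes are kept.

Step 2
Reactants: 2 geranylgeranyl bromide; 3 acetaldehyde; 4 tert-butylamine
Product: 8 (4E,8E,12E)-5,9,13,17-tetramethyloctadeca-4,8,12,16-tetraenal, via tert-butylimine of acetaldehyde 5 (not isolated), via lithium aza-enolate 6 (not isolated), via alkylated tert-butylimine 7 (not isolated)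
Conditions: 3 + 4 (1.6 equiv each), 4 Å molecular sieves, THF, 0 °C; filtrate into LiN(iPr)2 (1.5 equiv), THF, −78 → 0 °C; 2, −78 °C → rt; then 1 M aq. oxalic acid, pentane, rt
Reagents that add atoms: water, O
Why: Stork metalloenamine alkylation: the lithium aza-enolate of the acetaldehyde imine attacks the primary allylic bromide by SN2 at the unsubstituted terminus (E-geometry kept, mono-alkylation), and mild two-phase acid hydrolysis frees the homologated aldehyde without touching the trisubstituted alkenes.

Step 3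
Reactants: 8 (4E,8E,12E)-5,9,13,17-tetramethyloctadeca-4,8,12,16-tetraenal; 9 methylglyoxal
Product: 10 (2S,3R)-3-hydroxy-4-oxo-2-geranylgeranylpentanal
Conditions: 9 (40% in water, 3 equiv), (S)-α,α-bis[3,5-bis(trifluoromethyl)phenyl]pyrrolidin-2-ylmethanol (10 mol%), THF, 4 °C, 48 h; cold extractive work-up, used at once
Reagents that add atoms: none
Why: Proposed new method: an enamine-catalysed direct cross-aldol in which the (S)-diarylprolinol turns 8 into its E-enamine and its hydroxyl hydrogen-bonds the aldehyde carbonyl of methylglyoxal (far more electrophilic than its ketone or than 8) in a proline-like chair transition state, which forms the C4–C5 bond and sets C2 as S and C3 as R in the anti relationship that becomes cis on the ring; the closest known reaction type is the diarylprolinol-catalysed anti-selective cross-aldol of aldehydes with ethyl glyoxylate or aqueous glyoxal, and an enolisable 2-oxoaldehyde has not, to my knowledge, been used as the acceptor.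

Step 4
Reactants: 10 (2S,3R)-3-hydroxy-4-oxo-2-geranylgeranylpentanal
Product: 11 (2S,3R)-4-oxo-2-geranylgeranyl-3-(triethylsilyloxy)pentanal
Conditions: TESOTf (1.2 equiv), 2,6-lutidine (2 equiv), CH2Cl2, −78 °C, 30 min
Reagents that add atoms: triethylsilyl trifluoromethanesulfonate, CC[Si](CC)(CC)OS(=O)(=O)C(F)(F)F
Why: Silyl ether formation with TESOTf and 2,6-lutidine at −78 °C is faster than enolisation or retro-aldol, so both stereocentres are kept and the hydroxyl is masked against the basic ylide and the later amine chemistry.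

Step 5
Reactants: 11 (2S,3R)-4-oxo-2-geranylgeranyl-3-(triethylsilyloxy)pentanal
Product: 13 (3R,4R)-4-geranylgeranyl-3-(triethylsilyloxy)heptane-2,6-dione, via ethyl enol ether 12 (not isolated)
Conditions: Ph3P·HBr (1.6 equiv), ethyl vinyl ether (1.8 equiv), CH2Cl2, rt, then solvent exchange to THF; KN(SiMe3)2 (1.5 equiv), −78 °C; 11, −78 → −20 °C; then 0.1 M aq. oxalic acid, THF, 0 °C, 20 min
Reagents that add atoms: ethyl vinyl ether, C=COCC; water, O
Why: Wittig olefination followed by enol ether hydrolysis (aldehyde to homologous methyl ketone): the 1-ethoxyethylidene phosphorane reacts at −78 °C with the aldehyde far faster than with the hindered α-silyloxy ketone, and buffered aqueous acid hydrolyses enol ether 12 to the methyl ketone while the TES ether, C4 and C5 are untouched.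

Step 6
Reactants: 13 (3R,4R)-4-geranylgeranyl-3-(triethylsilyloxy)heptane-2,6-dione
Product: 15 (4R,5R)-4-hydroxy-3-methyl-5-geranylgeranylcyclohex-2-en-1-one, via silyl-protected enone 14 (not isolated)
Conditions: pyrrolidine (0.3 equiv), AcOH (0.3 equiv), THF, 23 °C, 12 h; then 1 M aq. HCl, 23 °C, 1 h
Reagents that add atoms: none
Why: Intramolecular enamine aldol condensation: pyrrolidine forms the enamine of the unhindered C1 methyl ketone, whose methyl carbon adds to the more electrophilic α-silyloxy ketone through the only strain-free (six-membered) closure and loses water to give enone 14 without epimerising C4 (the hindered ketone does not form an enamine, and the silyl group blocks isomerisation of the γ-oxy-enone to the 1,4-dione), and dilute HCl then cleaves the TES ether.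

## Compound list

1 | (2E,6E,10E)-geranylgeraniol, (2E,6E,10E)-3,7,11,15-tetramethylhexadeca-2,6,10,14-tetraen-1-ol | CC(C)=CCC/C(C)=C/CC/C(C)=C/CC/C(C)=C/CO | starting material
2 | geranylgeranyl bromide, (2E,6E,10E)-1-bromo-3,7,11,15-tetramethylhexadeca-2,6,10,14-tetraene | CC(C)=CCC/C(C)=C/CC/C(C)=C/CC/C(C)=C/CBr | intermediate
3 | acetaldehyde | CC=O | starting material
4 | tert-butylamine | CC(C)(C)N | starting material
5 | (E)-N-tert-butylethanimine | C/C=N/C(C)(C)C | intermediate
6 | lithium aza-enolate of 5, lithium N-tert-butyl-N-vinylamide | [Li+].C=C[N-]C(C)(C)C | intermediate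
7 | N-tert-butylimine of (4E,8E,12E)-5,9,13,17-tetramethyloctadeca-4,8,12,16-tetraenal | CC(C)=CCC/C(C)=C/CC/C(C)=C/CC/C(C)=C/CC/C=N/C(C)(C)C | intermediate
8 | (4E,8E,12E)-5,9,13,17-tetramethyloctadeca-4,8,12,16-tetraenal | CC(C)=CCC/C(C)=C/CC/C(C)=C/CC/C(C)=C/CCC=O | intermediate
9 | methylglyoxal (2-oxopropanal) | CC(=O)C=O | starting material
10 | (2S,3R)-3-hydroxy-4-oxo-2-geranylgeranylpentanal | CC(C)=CCC/C(C)=C/CC/C(C)=C/CC/C(C)=C/C[C@H](C=O)[C@@H](O)C(C)=O | intermediate
11 | (2S,3R)-4-oxo-2-geranylgeranyl-3-(triethylsilyloxy)pentanal | CC(C)=CCC/C(C)=C/CC/C(C)=C/CC/C(C)=C/C[C@H](C=O)[C@@H](O[Si](CC)(CC)CC)C(C)=O | intermediate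
12 | (3R,4R)-6-ethoxy-4-geranylgeranyl-3-(triethylsilyloxy)hept-5-en-2-one (E/Z mixture) | CC(C)=CCC/C(C)=C/CC/C(C)=C/CC/C(C)=C/C[C@H](C=C(C)OCC)[C@@H](O[Si](CC)(CC)CC)C(C)=O | intermediate
13 | (3R,4R)-4-geranylgeranyl-3-(triethylsilyloxy)heptane-2,6-dione | CC(C)=CCC/C(C)=C/CC/C(C)=C/CC/C(C)=C/C[C@H](CC(C)=O)[C@@H](O[Si](CC)(CC)CC)C(C)=O | intermediate
14 | (4R,5R)-3-methyl-5-geranylgeranyl-4-(triethylsilyloxy)cyclohex-2-en-1-one | CC(C)=CCC/C(C)=C/CC/C(C)=C/CC/C(C)=C/C[C@@H]1CC(=O)C=C(C)[C@@H]1O[Si](CC)(CC)CC | intermediate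
15 | (4R,5R)-4-hydroxy-3-methyl-5-[(2E,6E,10E)-3,7,11,15-tetramethylhexadeca-2,6,10,14-tetraen-1-yl]cyclohex-2-en-1-one | CC(C)=CCC/C(C)=C/CC/C(C)=C/CC/C(C)=C/C[C@@H]1CC(=O)C=C(C)[C@@H]1O | target

## Step count and risks

Total step count: 6. Longest linear sequence: 6 steps (1 → 2 → 8 → 10 → 11 → 13 → 15).

The three steps most likely to fail are steps 3, 5 and 6.

Step 3 is the proposed new reaction. The risks are attack at the ketone carbonyl or slow reaction of hydrated methylglyoxal, erosion of the anti ratio, and the untested facial sense with this acceptor. The fallback uses only known chemistry and sets out from 8. A cross-aldol with ethyl glyoxylate under the same diarylprolinol (an established acceptor for this catalyst, anti-selective) gives ethyl (2R,3S)-3-formyl-2-hydroxy ester F1. TESOTf and 2,6-lutidine give its silyl ether F2. Wittig olefination with the 1-ethoxyethylidene phosphorane, without acid work-up, gives enol ether ester F3. Me(MeO)NH·HCl with iPrMgCl gives Weinreb amide F4, and MeMgBr converts this into the methyl ketone 12. The fallback comes back to the route at 12, which is hydrolysed to 13 as in step 5.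

Step 5 may fail because the hindered, basic ylide reacts slowly or epimerises the α-centre of 11. The fallback sets out from 11. Wittig reaction with Ph3P=CHOMe (from Ph3P(CH2OMe)Cl and KN(SiMe3)2), a smaller and well-behaved ylide, gives methyl enol ether F5. Buffered aqueous oxalic acid gives the one-carbon-longer aldehyde F6. MeTi(OiPr)3 adds to the aldehyde in the presence of the ketone to give secondary alcohol F7, and Dess–Martin periodinane oxidises this to 13, where the route is rejoined.

Step 6 may give the regioisomeric enone, or amine-mediated isomerisation of the γ-oxy-enone. The fallback sets out from 12, kept by leaving out the acid work-up of step 5. Anhydrous camphorsulfonic acid (10 mol%) in CH2Cl2 at 0 °C lets the oxocarbenium/2-ethoxyalkene pair, which can only be nucleophilic on the C1 side, close onto the C3 ketone and lose water to give ethoxydiene F8. Dilute aqueous HCl hydrolyses F8 to 14, where the route is rejoined, and on to 15.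

## Further compounds

F1 | step 3 | ethyl (2R,3S,5E,9E,13E)-3-formyl-2-hydroxy-6,10,14,18-tetramethylnonadeca-5,9,13,17-tetraenoate | CC(C)=CCC/C(C)=C/CC/C(C)=C/CC/C(C)=C/C[C@H](C=O)[C@@H](O)C(=O)OCC
F2 | step 3 | ethyl (2R,3S,5E,9E,13E)-3-formyl-6,10,14,18-tetramethyl-2-(triethylsilyloxy)nonadeca-5,9,13,17-tetraenoate | CC(C)=CCC/C(C)=C/CC/C(C)=C/CC/C(C)=C/C[C@H](C=O)[C@@H](O[Si](CC)(CC)CC)C(=O)OCC
F3 | step 3 | ethyl (2R,3R,5E,9E,13E)-3-(2-ethoxyprop-1-en-1-yl)-6,10,14,18-tetramethyl-2-(triethylsilyloxy)nonadeca-5,9,13,17-tetraenoate | CC(C)=CCC/C(C)=C/CC/C(C)=C/CC/C(C)=C/C[C@H](C=C(C)OCC)[C@@H](O[Si](CC)(CC)CC)C(=O)OCC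
F4 | step 3 | (2R,3R,5E,9E,13E)-3-(2-ethoxyprop-1-en-1-yl)-N-methoxy-N,6,10,14,18-pentamethyl-2-(triethylsilyloxy)nonadeca-5,9,13,17-tetraenamide | CC(C)=CCC/C(C)=C/CC/C(C)=C/CC/C(C)=C/C[C@H](C=C(C)OCC)[C@@H](O[Si](CC)(CC)CC)C(=O)N(C)OC
F5 | step 5 | (3R,4R)-4-geranylgeranyl-6-methoxy-3-(triethylsilyloxy)hex-5-en-2-one (E/Z mixture) | CC(C)=CCC/C(C)=C/CC/C(C)=C/CC/C(C)=C/C[C@H](C=COC)[C@@H](O[Si](CC)(CC)CC)C(C)=O
F6 | step 5 | (3R,4R)-3-geranylgeranyl-5-oxo-4-(triethylsilyloxy)hexanal | CC(C)=CCC/C(C)=C/CC/C(C)=C/CC/C(C)=C/C[C@H](CC=O)[C@@H](O[Si](CC)(CC)CC)C(C)=O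
F7 | step 5 | (3R,4R)-4-geranylgeranyl-6-hydroxy-3-(triethylsilyloxy)heptan-2-one (both C6 epimers) | CC(C)=CCC/C(C)=C/CC/C(C)=C/CC/C(C)=C/C[C@H](CC(C)O)[C@@H](O[Si](CC)(CC)CC)C(C)=O
F8 | step 6 | {[(1R,6R)-4-ethoxy-6-geranylgeranyl-2-methylcyclohexa-2,4-dien-1-yl]oxy}triethylsilane | CC(C)=CCC/C(C)=C/CC/C(C)=C/CC/C(C)=C/C[C@@H]1C=C(OCC)C=C(C)[C@@H]1O[Si](CC)(CC)CC
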